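**Numbering.** Compounds 1–23 are numbered in the order in which they first appear in the steps (full list after step 13). The landmarks are pyranone sulfoxide 9, diene 13, cycloaddition product 17, diol 20 and target 23.

## Analysis of the target

Compound 23 is a flavonol: a 4H-chromen-4-one (benzo ring A fused to pyranone ring C through C4a–C8a) with a 4-hydroxyphenyl group (ring B) at C2, phenolic hydroxyls at C5 and C7, and a hydrogen sulfate ester on the enolic oxygen at C3. The molecule is flat and has no stereocentre, so any stereocentre made on the way is transient. The sensitive group is the O3 sulfate monoester, which is cleaved by protic and Lewis acids (the free acid promotes its own hydrolysis). The three free phenols add sensitivity to oxidants and strong base. The real difficulty is regiochemical: O3, O5, O7 and O4' must be told apart so that only O3 is sulfated, and every operation after sulfation must be neutral. O5 is tied to the C4 carbonyl by a six-membered hydrogen bond and can stay free, but O7 and O4' need a group that leaves under neutral conditions, and O3 needs one orthogonal to it. The plan rests on ring A: C4a, C5, C6, C7, C8 and C8a form a resorcinol-type ring, oxygenated at C5 and C7 and fused to ring C at C4a–C8a. A pyranone double bond can supply C4a and C8a, and a butadiene oxygenated at C1 and C3 can supply C5 to C8 with both oxygens already in place.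

## Retrosynthetic reasoning

**Sulfate and benzyl groups (23 back to 20).** The sulfate is the most fragile part, so it goes on late and is followed only by a neutral step. Target 23 is traced through its triethylammonium salt 22 to dibenzyl ether 21 by cutting the two O–CH2Ph bonds at O7 and O4', because hydrogenolysis leaves S–O bonds alone. Cutting the O3–S bond of 21 leads to diol 20. In 20 the O5 hydroxyl is held by the C4 carbonyl, so only O3 is open to a mild sulfating agent.

**Ethers flanking the carbonyl (20 back to 17).** Diol 20 comes from 18 by cleaving the methyl ether at O5 and the methoxymethyl acetal at O3. Both lie next to the C4 carbonyl and are within reach of a chelating Lewis acid and of acid, whereas the benzyl ethers at O7 and O4' are not. Ether 18 comes from phenol 17 by benzylating its single free hydroxyl, so O7 is capped before O3 is freed.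

**Ring A (17 back to 9 and 13).** The bonds C4a–C5 and C8–C8a are cut. This removes C5 to C8 with both oxygens in one operation and leaves a monocyclic pyranone, 9, that already carries ring B and O3 with its own protecting group. O3 therefore never has to be distinguished from free ring A oxygens. The forward reaction must add diene 13 across C5=C6 of 9, expel the sulfur residue from C4a together with the hydrogen at C8a, and lose one methoxy group from C5 to reach the arene. The sulfinyl group sits on C5 for three reasons: it activates the double bond, it makes C6 the acceptor carbon so that the 5,7-pattern results, and it leaves afterwards.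

**Diene (13 back to 10 and 11).** Diene 13 is the silyl enol ether of enone 12. Its ketene acetal carbon carries two methoxy groups, which an ester enolate cannot supply. The C2–C3 bond of 12 is therefore cut to give ketene acetal 10, which brings both methoxy groups, and acetyl chloride 11.

**Sulfur at C5 (9 back to 5).** Sulfoxide 9 comes from sulfide 8 by oxidation. The C5–S bond of 8 is cut to vinyl bromide 6 and thiol 7. The coupling has to be palladium-mediated, because C5 is the α-carbon of the enone and a thiolate would add at C6 instead. Bromide 6 comes from 5 by electrophilic substitution at C5, the only unsubstituted nucleophilic ring carbon.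

**Ring B (5 back to 1).** The C2–aryl bond is cut to bromide 3 and boronic acid 4. Bromide 3 comes from 2 by capping O3, and 2 from pyranone 1, whose free hydroxyl directs bromination to C2. Pyranone 1 is chosen because it already has the oxidation level of a 3-hydroxy-4-pyranone. An oxidative furan ring expansion of the Achmatowicz type was considered for this ring, but it ends two hydrogens richer than 5 and would need a further oxidation.

## Alternatives that were turned down

**Alternative 1:** Ring C is cut at C4a–C4, C4–C3 and O1–C2, leading to 3,5-bis(benzyloxy)-2-iodophenol (A2), 1-(benzyloxy)-4-ethynylbenzene (A3) and carbon monoxide (A4). In the forward direction zerovalent palladium inserts into the C–I bond of A2 and takes up A4, the acylpalladium species is alkynylated by A3, and the phenol oxygen closes onto the ynone. The product is 5,7-bis(benzyloxy)-2-[4-(benzyloxy)phenyl]-4H-chromen-4-one (A1).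
- For it: three bonds and a ring form in one convergent operation, the reaction class has direct precedent for flavones, and both aromatic rings are bought ready-made. It would be several steps shorter than the chosen route and is the stronger plan on precedent and length.
- Against it: A1 has hydrogen at C3, so the oxygen on which the target turns must be added afterwards by metalation–oxidation or epoxidation. The closure can go 5-exo to an aurone as well as 6-endo. A2 requires iodination at one particular position of a phenol in which all three free positions are activated.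
- In its place the chosen route offers an O3 that is present from 1 onwards and separately protected, and a ring A pattern fixed by the polarity of a cycloaddition, not by a selective halogenation.

**Alternative 2:** Ring C is cut at C4–C4a and O1–C2, giving phloroglucinol (A6) and ethyl 2-(benzyloxy)-3-(4-hydroxyphenyl)-3-oxopropanoate (A7, racemic at its enolizable carbon). Heated without solvent, a ring carbon of A6 is acylated by the ester carbon of A7 and the neighbouring hydroxyl condenses with the ketone (a Simonis-type pyrocondensation). The product is 3-(benzyloxy)-5,7-dihydroxy-2-(4-hydroxyphenyl)-4H-chromen-4-one (A5).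
- For it: the symmetry of A6 removes any regiochemical question in ring A, O3 arrives with the keto ester, and the whole skeleton stands after one step from cheap materials. No other plan comes near it in step count.
- Against it: the condensation needs temperatures at which the benzyl ether and the free phenol of A7 are at risk and at which the Pechmann pathway to the isomeric 4-arylcoumarin competes. A5 also has the protecting pattern inverted (O3 blocked, O7 and O4' free). O7 and O4' must be capped with groups that survive hydrogenolysis, O3 debenzylated and sulfated, and the caps removed, which is four further operations.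
- In its place the chosen route, though longer, delivers 20 with exactly the pattern that sulfation needs, at temperatures no higher than about 100 °C.

**Alternative 3:** Ring C is cut at C3–C4 and O1–C8a, giving 1-[4-(benzyloxy)phenyl]-2-(methoxymethoxy)ethan-1-one (A9) and 2,4,6-trifluorobenzoyl chloride (A10). The lithium enolate of A9 is C-acylated by A10, and the enolate oxygen of the diketone displaces an ortho fluoride by addition–elimination. The product of this key step is 2-[4-(benzyloxy)phenyl]-5,7-difluoro-3-(methoxymethoxy)-4H-chromen-4-one A8. The two fluorides of A8 must then be exchanged for oxygen.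
- For it: the sequence to A8 is short and built on two reliable reaction types. O3 and O4' of A8 carry the same orthogonal pair of groups as in 9, so the end game would be the same. It is equal or better in length and in precedent for ring C.
- Against it: in A8 ring A arrives at the wrong oxidation level. The two C–F bonds of A8 must become C–O bonds by intermolecular substitution with an alkoxide, the second on a ring that the first alkoxy group has deactivated. The same alkoxide can attack C2 of A8 and open ring C, and O- versus C-acylation of the enolate of A9 is a further question.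
- In its place the chosen route brings the ring A oxygens in as oxygens, at the final oxidation level and in positions fixed by the cycloaddition, and needs no strongly basic nucleophile once the chromone exists.

Key step: step 9

Assumption: the target is taken as the free hydrogen sulfate as drawn; because such esters hydrolyse under their own acidity it is set free from its ammonium salt only at the very end, cold, and kept in dilute solution or frozen. Sulfoxide 9 is used as the racemate, since its configuration is lost in step 9.

## Route

Step 1
Reactants: 1 3-hydroxy-4H-pyran-4-one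
Product: 2 2-bromo-3-hydroxy-4H-pyran-4-one
Conditions: NBS, MeCN, 0 °C to rt
Reagents that add atoms: N-bromosuccinimide, O=C1CCC(=O)N1Br
Why: Electrophilic bromination of an enol: the free 3-hydroxyl makes C2 (enol β-carbon, also flanked by O1) the most nucleophilic ring carbon, the position at which 3-hydroxy-4-pyranones undergo halogenation, aminomethylation and aldol reactions.

Step 2
Reactants: 2 2-bromo-3-hydroxy-4H-pyran-4-one
Product: 3 2-bromo-3-(methoxymethoxy)-4H-pyran-4-one
Conditions: MOMCl, iPr2NEt, CH2Cl2, 0 °C to rt
Reagents that add atoms: chloromethyl methyl ether, COCCl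
Why: Williamson-type O-alkylation of the acidic enolic hydroxyl; the methoxymethyl acetal should stand palladium catalysis, peracid, heat and carbonate, and leaves with acid without touching benzyl ethers.

Step 3
Reactants: 3 2-bromo-3-(methoxymethoxy)-4H-pyran-4-one; 4 [4-(benzyloxy)phenyl]boronic acid
Product: 5 2-[4-(benzyloxy)phenyl]-3-(methoxymethoxy)-4H-pyran-4-one
Conditions: Pd(dppf)Cl2, K3PO4, 1,4-dioxane–H2O, 80 °C
Reagents that add atoms: none
Why: Suzuki–Miyaura coupling; the C2–Br bond is a vinylogous acyl bromide and should add readily to zerovalent palladium, and the mild phosphate base spares the pyranone ring.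

Step 4
Reactants: 5 2-[4-(benzyloxy)phenyl]-3-(methoxymethoxy)-4H-pyran-4-one
Product: 6 2-[4-(benzyloxy)phenyl]-5-bromo-3-(methoxymethoxy)-4H-pyran-4-one
Conditions: NBS, DMF, rt, dark
Reagents that add atoms: N-bromosuccinimide, O=C1CCC(=O)N1Br
Why: Electrophilic α-bromination of a vinylogous ester, the usual halogenation mode of 4-pyranones: O1 donates through C6 onto C5, the only unsubstituted nucleophilic ring carbon, while ring B is deactivated by conjugation with the carbonyl; no acid is set free, so the acetal should survive.

Step 5
Reactants: 6 2-[4-(benzyloxy)phenyl]-5-bromo-3-(methoxymethoxy)-4H-pyran-4-one; 7 4-methylbenzenethiol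
Product: 8 2-[4-(benzyloxy)phenyl]-3-(methoxymethoxy)-5-[(4-methylphenyl)sulfanyl]-4H-pyran-4-one
Conditions: Pd2(dba)3, Xantphos, iPr2NEt, 1,4-dioxane, 100 °C
Reagents that add atoms: none
Why: Palladium-catalysed C–S cross-coupling of a vinyl bromide with an arenethiol; the substitution has to be metal-mediated because C5 is not the electrophilic carbon of the enone, and the wide-bite-angle bisphosphine keeps the catalyst active in the presence of thiolate.

Step 6
Reactants: 8 2-[4-(benzyloxy)phenyl]-3-(methoxymethoxy)-5-[(4-methylphenyl)sulfanyl]-4H-pyran-4-one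
Product: 9 2-[4-(benzyloxy)phenyl]-3-(methoxymethoxy)-5-[(4-methylphenyl)sulfinyl]-4H-pyran-4-one (racemic at sulfur)
Conditions: mCPBA (1.0 equiv), CH2Cl2, −20 °C
Reagents that add atoms: 3-chloroperoxybenzoic acid, O=C(OO)c1cccc(Cl)c1
Why: Chemoselective sulfide-to-sulfoxide oxidation with one equivalent of peracid at low temperature; the electron-poor pyranone double bonds should not compete, and the racemate suffices because sulfur leaves in step 9.

Step 7
Reactants: 10 1,1-dimethoxyethene; 11 acetyl chloride
Product: 12 4,4-dimethoxybut-3-en-2-one
Conditions: Et3N, Et2O, 0 °C to rt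
Reagents that add atoms: none
Why: C-Acylation of a ketene acetal, which is strongly nucleophilic at its methylene carbon; the amine removes the proton between the carbonyl and the dioxocarbenium carbon and leaves the conjugated push–pull enone.

Step 8
Reactants: 12 4,4-dimethoxybut-3-en-2-one
Product: 13 1,1-dimethoxy-3-[(trimethylsilyl)oxy]buta-1,3-diene
Conditions: TMSCl, Et3N, ZnCl2 (cat.), toluene, 40 °C
Reagents that add atoms: chlorotrimethylsilane, C[Si](C)(C)Cl
Why: Silyl enol ether formation at the only enolizable position, the methyl ketone, under the amine/ZnCl2/chlorosilane conditions commonly used to turn β-alkoxy enones into 2-silyloxydienes.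

Step 9
Reactants: 9 2-[4-(benzyloxy)phenyl]-3-(methoxymethoxy)-5-[(4-methylphenyl)sulfinyl]-4H-pyran-4-one; 13 1,1-dimethoxy-3-[(trimethylsilyl)oxy]buta-1,3-diene
Product: 17 2-[4-(benzyloxy)phenyl]-7-hydroxy-5-methoxy-3-(methoxymethoxy)-4H-chromen-4-one, via cis-fused sulfinyl cycloadduct 14 (not isolated), via 5,5-dimethoxy-5,8-dihydrochromenone 15 (not isolated), via 7-O-trimethylsilyl chromone 16 (not isolated)
Conditions: 13 (3 equiv), toluene, 100 °C; then AcOH, THF–H2O, rt
Reagents that add atoms: none
Why: Proposed new method: the C5=C6 bond of 9 is polarized by the C4 carbonyl and the sulfinyl group, both attached to C5, so C6 is the acceptor carbon; the methylene terminus of 13, which carries the largest HOMO coefficient, should bond to C6 (new C8–C8a bond) and the ketene acetal carbon to C5 (new C4a–C5 bond) in an asynchronous normal-demand (4+2) cycloaddition that closes ring A by intermolecular annulation and gives 14. The closest known reactions are cycloadditions of 3-sulfinylchromones, sulfinylquinones and halogenated quinones with 1,3-dioxygenated butadienes followed by elimination to the arene; a monocyclic 3-alkoxy-2-aryl-4-pyranone has not been used in this way. Suprafacial addition leaves the sulfinyl group at C4a and the hydrogen at C8a cis, as thermal syn elimination of the sulfenic acid requires, and this restores the C4a=C8a double bond (15). Vinylogous loss of methanol from the acetal carbon with a proton from C8 then aromatizes the ring (16), and mild acid cleaves the aryl silyl ether to 17. The two carbon stereocentres of 14 and the sulfur centre are destroyed in the same flask, so nothing has to be controlled stereochemically. The selectivity needed is regiochemical (5,7- against 6,8-oxygenation) and is secured by the sulfinyl group, which with the carbonyl makes C6 the acceptor; site selectivity follows from the other ring double bond, C2=C3, being tetrasubstituted and donor-substituted. An excess of 13 is used because the sulfenic acid and methanol set free consume diene.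

Step 10
Reactants: 17 2-[4-(benzyloxy)phenyl]-7-hydroxy-5-methoxy-3-(methoxymethoxy)-4H-chromen-4-one
Product: 18 7-(benzyloxy)-2-[4-(benzyloxy)phenyl]-5-methoxy-3-(methoxymethoxy)-4H-chromen-4-one
Conditions: BnBr, K2CO3, DMF, rt
Reagents that add atoms: benzyl bromide, BrCc1ccccc1
Why: Williamson etherification of the only free hydroxyl; the 7-hydroxyl is a vinylogous carboxylic acid and should be deprotonated by carbonate at room temperature.

Step 11
Reactants: 18 7-(benzyloxy)-2-[4-(benzyloxy)phenyl]-5-methoxy-3-(methoxymethoxy)-4H-chromen-4-one
Product: 20 7-(benzyloxy)-2-[4-(benzyloxy)phenyl]-3,5-dihydroxy-4H-chromen-4-one, via 5-hydroxy 3-methoxymethyl ether 19 (not isolated)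
Conditions: MgI2·OEt2, toluene–Et2O, 80 °C; then 2 M HCl, MeOH–THF, 50 °C
Reagents that add atoms: none
Why: Chelation-controlled dealkylation: magnesium bridges the C4 carbonyl and O5 and iodide removes the methyl group by SN2 attack, while the unchelated benzyl ethers at O7 and O4' are not activated; acidic methanolysis then removes the acetal at O3, and any part of it already lost to the Lewis acid ends in the same product.

Step 12
Reactants: 20 7-(benzyloxy)-2-[4-(benzyloxy)phenyl]-3,5-dihydroxy-4H-chromen-4-one
Product: 21 triethylammonium 7-(benzyloxy)-2-[4-(benzyloxy)phenyl]-5-hydroxy-4-oxo-4H-chromen-3-yl sulfate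
Conditions: SO3·NEt3, Et3N, DMF, 50 °C
Reagents that add atoms: sulfur trioxide–triethylamine complex, CC[N+](CC)(CC)S(=O)(=O)[O-]
Why: O-Sulfation with an amine–sulfur trioxide complex; O3 should be the only hydroxyl that reacts because the O5 hydroxyl is held in a six-membered hydrogen bond to the C4 carbonyl and is both less acidic and less nucleophilic.

Step 13
Reactants: 21 triethylammonium 7-(benzyloxy)-2-[4-(benzyloxy)phenyl]-5-hydroxy-4-oxo-4H-chromen-3-yl sulfate
Product: 23 kaempferol 3-O-sulfate (5,7-dihydroxy-2-(4-hydroxyphenyl)-4-oxo-4H-chromen-3-yl hydrogen sulfate), via triethylammonium kaempferol 3-sulfate 22 (not isolated)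
Conditions: H2 (1 atm), Pd/C, MeOH–THF, rt; then Dowex 50W (H+ form), H2O–MeOH, 0 °C
Reagents that add atoms: none
Why: Hydrogenolysis of the two aryl benzyl ethers is neutral and should leave the sulfate monoester and the tetrasubstituted C2=C3 bond alone; cold cation exchange then replaces triethylammonium by a proton.

## Compound list

1 | 3-hydroxy-4H-pyran-4-one | O=c1ccocc1O | starting material
2 | 2-bromo-3-hydroxy-4H-pyran-4-one | O=c1ccoc(Br)c1O | intermediate
3 | 2-bromo-3-(methoxymethoxy)-4H-pyran-4-one | COCOc1c(Br)occc1=O | intermediate
4 | [4-(benzyloxy)phenyl]boronic acid | OB(O)c1ccc(OCc2ccccc2)cc1 | starting material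
5 | 2-[4-(benzyloxy)phenyl]-3-(methoxymethoxy)-4H-pyran-4-one | COCOc1c(-c2ccc(OCc3ccccc3)cc2)occc1=O | intermediate
6 | 2-[4-(benzyloxy)phenyl]-5-bromo-3-(methoxymethoxy)-4H-pyran-4-one | COCOc1c(-c2ccc(OCc3ccccc3)cc2)occ(Br)c1=O | intermediate
7 | 4-methylbenzenethiol | Cc1ccc(S)cc1 | starting material
8 | 2-[4-(benzyloxy)phenyl]-3-(methoxymethoxy)-5-[(4-methylphenyl)sulfanyl]-4H-pyran-4-one | COCOc1c(-c2ccc(OCc3ccccc3)cc2)occ(Sc2ccc(C)cc2)c1=O | intermediate
9 | 2-[4-(benzyloxy)phenyl]-3-(methoxymethoxy)-5-[(4-methylphenyl)sulfinyl]-4H-pyran-4-one (racemic at sulfur) | COCOc1c(-c2ccc(OCc3ccccc3)cc2)occ(S(=O)c2ccc(C)cc2)c1=O | intermediate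
10 | 1,1-dimethoxyethene | C=C(OC)OC | starting material
11 | acetyl chloride | CC(=O)Cl | starting material
12 | 4,4-dimethoxybut-3-en-2-one | CC(=O)C=C(OC)OC | intermediate
13 | 1,1-dimethoxy-3-[(trimethylsilyl)oxy]buta-1,3-diene | C=C(O[Si](C)(C)C)C=C(OC)OC | intermediate
14 | cis-2-[4-(benzyloxy)phenyl]-5,5-dimethoxy-3-(methoxymethoxy)-4a-[(4-methylphenyl)sulfinyl]-7-[(trimethylsilyl)oxy]-4a,5,8,8a-tetrahydro-4H-chromen-4-one (racemic; sulfinyl group at C4a and hydrogen at C8a cis, one enantiomer drawn; both sulfur epimers) | COCOC1=C(c2ccc(OCc3ccccc3)cc2)O[C@H]2CC(O[Si](C)(C)C)=CC(OC)(OC)[C@@]2(S(=O)c2ccc(C)cc2)C1=O | intermediate (not isolated)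
15 | 2-[4-(benzyloxy)phenyl]-5,5-dimethoxy-3-(methoxymethoxy)-7-[(trimethylsilyl)oxy]-5,8-dihydro-4H-chromen-4-one | COCOc1c(-c2ccc(OCc3ccccc3)cc2)oc2c(c1=O)C(OC)(OC)C=C(O[Si](C)(C)C)C2 | intermediate (not isolated)
16 | 2-[4-(benzyloxy)phenyl]-5-methoxy-3-(methoxymethoxy)-7-[(trimethylsilyl)oxy]-4H-chromen-4-one | O=c1c(OCOC)c(-c2ccc(OCc3ccccc3)cc2)oc2cc(O[Si](C)(C)C)cc(OC)c12 | intermediate (not isolated)
17 | 2-[4-(benzyloxy)phenyl]-7-hydroxy-5-methoxy-3-(methoxymethoxy)-4H-chromen-4-one | O=c1c(OCOC)c(-c2ccc(OCc3ccccc3)cc2)oc2cc(O)cc(OC)c12 | intermediate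
18 | 7-(benzyloxy)-2-[4-(benzyloxy)phenyl]-5-methoxy-3-(methoxymethoxy)-4H-chromen-4-one | O=c1c(OCOC)c(-c2ccc(OCc3ccccc3)cc2)oc2cc(OCc3ccccc3)cc(OC)c12 | intermediate
19 | 7-(benzyloxy)-2-[4-(benzyloxy)phenyl]-5-hydroxy-3-(methoxymethoxy)-4H-chromen-4-one | O=c1c(OCOC)c(-c2ccc(OCc3ccccc3)cc2)oc2cc(OCc3ccccc3)cc(O)c12 | intermediate (not isolated)
20 | 7-(benzyloxy)-2-[4-(benzyloxy)phenyl]-3,5-dihydroxy-4H-chromen-4-one | O=c1c(O)c(-c2ccc(OCc3ccccc3)cc2)oc2cc(OCc3ccccc3)cc(O)c12 | intermediate
21 | triethylammonium 7-(benzyloxy)-2-[4-(benzyloxy)phenyl]-5-hydroxy-4-oxo-4H-chromen-3-yl sulfate | O=c1c(OS(=O)(=O)[O-])c(-c2ccc(OCc3ccccc3)cc2)oc2cc(OCc3ccccc3)cc(O)c12.CC[NH+](CC)CC | intermediate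
22 | triethylammonium 5,7-dihydroxy-2-(4-hydroxyphenyl)-4-oxo-4H-chromen-3-yl sulfate | O=c1c(OS(=O)(=O)[O-])c(-c2ccc(O)cc2)oc2cc(O)cc(O)c12.CC[NH+](CC)CC | intermediate (not isolated)
23 | kaempferol 3-O-sulfate, 5,7-dihydroxy-2-(4-hydroxyphenyl)-4-oxo-4H-chromen-3-yl hydrogen sulfate | O=c1c(OS(=O)(=O)O)c(-c2ccc(O)cc2)oc2cc(O)cc(O)c12 | target

## Step count and least certain steps

Total step count: 13 steps. Longest linear sequence: 11 steps (steps 1–6 and 9–13); the diene branch (steps 7 and 8) joins at step 9.

**Step 9 (key step, new method).** The cycloaddition may be too slow on a double bond that is still part of a cross-conjugated vinylogous ester, so that thermal decay of 13, or its consumption by the sulfenic acid and methanol set free, wins. The diene may also add through its methylene end only, without ring closure, or the aromatization may stall at the dihydro stage. The fallback uses known chemistry, gives up the benzannulation and builds the flavonol on a preformed ring A; it sets out from boronic acid 4 and comes back at 22. 5,7-Dihydroxy-4H-chromen-4-one F1 is benzylated on both oxygens (BnBr, K2CO3, DMF, 80 °C) to 5,7-bis(benzyloxy)-4H-chromen-4-one F2. Conjugate addition of 4 to C2 of F2 under a divalent palladium catalyst (Pd(O2CCF3)2, 2,2'-bipyridine, aqueous solvent) would give 5,7-bis(benzyloxy)-2-[4-(benzyloxy)phenyl]chroman-4-one F3. Dehydrogenation with I2 in hot pyridine would give 5,7-bis(benzyloxy)-2-[4-(benzyloxy)phenyl]-4H-chromen-4-one F4, the same flavone as A1. Lithiation at C3 with LiN(iPr)2, trapping with B(OMe)3 and oxidation with H2O2 would give 5,7-bis(benzyloxy)-2-[4-(benzyloxy)phenyl]-3-hydroxy-4H-chromen-4-one F5, whose only free hydroxyl is O3. Sulfation as in step 12 would give triethylammonium 5,7-bis(benzyloxy)-2-[4-(benzyloxy)phenyl]-4-oxo-4H-chromen-3-yl sulfate F6, and hydrogenolysis as in step 13 would remove the three benzyl groups and arrive at 22.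

**Step 4.** Bromination may go ortho to the benzyloxy group on ring B instead of at C5, or bromine may add across C5=C6 without loss of HBr. The fallback forms the C5–S bond directly by electrophilic sulfenylation; it sets out from 5 (with thiol 7) and comes back at 8. Thiol 7 is converted with N-chlorosuccinimide into 4-methylbenzenesulfenyl chloride F7, a soft electrophile that should attack the vinylogous ester carbon C5 of 5 in CH2Cl2 with pyridine at −20 °C. This gives sulfide 8 and bypasses bromide 6 and the cross-coupling.

**Step 7.** Chloride may demethylate the dioxocarbenium intermediate (giving a β-keto ester), the amine may turn 11 into ketene, or 10 may oligomerize. The fallback sets out from 11 and comes back at 12. AlCl3-mediated addition of 11 to 1,1-dichloroethene F8 gives 4,4,4-trichlorobutan-2-one F9, which loses HCl on distillation to 4,4-dichlorobut-3-en-2-one F10. Twofold addition–elimination with NaOMe in methanol then gives 12.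

**Step 11.** Demethylation may stall once the acetal at O3 has been lost and the freed O3 competes for magnesium, and the benzyl ethers may be slowly lost on prolonged heating with the Lewis acid. The fallback avoids the methyl ether altogether by letting O5 emerge free from the cycloaddition; it sets out from 9 and comes back at 19. Methyl 3-oxobutanoate F11 is silylated (TMSCl, Et3N) to methyl 3-[(trimethylsilyl)oxy]but-2-enoate F12. Deprotonation with LiN(iPr)2 and silylation give 1-methoxy-1,3-bis[(trimethylsilyl)oxy]buta-1,3-diene F13 (ketene acetal geometry immaterial). Cycloaddition with 9 as in step 9, loss of methanol from the mixed acetal and desilylation should give 2-[4-(benzyloxy)phenyl]-5,7-dihydroxy-3-(methoxymethoxy)-4H-chromen-4-one F14. Benzylation of the unchelated O7 (BnBr, K2CO3, acetone, rt) then gives 19, and the acid treatment of step 11 leads on to 20.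

**Step 12.** Conversion at the hydrogen-bonded O3 may be incomplete, the O5 hydroxyl may be sulfated under forcing conditions, or the sulfate may be lost during purification of the salt. The fallback carries the sulfate as a neutral protected diester; it sets out from 20 and comes back at 23. Treatment of 20 with 2,2,2-trichloroethyl chlorosulfate, Et3N and 4-(dimethylamino)pyridine in THF gives 7-(benzyloxy)-2-[4-(benzyloxy)phenyl]-5-hydroxy-4-oxo-4H-chromen-3-yl 2,2,2-trichloroethyl sulfate F15, which can be chromatographed. Pd/C with HCO2NH4 in methanol removes the trichloroethyl group and both benzyl groups and gives ammonium 5,7-dihydroxy-2-(4-hydroxyphenyl)-4-oxo-4H-chromen-3-yl sulfate F16. Cation exchange as in step 13 gives 23.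

## Further compounds

F1 | step 9 | 5,7-dihydroxy-4H-chromen-4-one | O=c1ccoc2cc(O)cc(O)c12
F2 | step 9 | 5,7-bis(benzyloxy)-4H-chromen-4-one | O=c1ccoc2cc(OCc3ccccc3)cc(OCc3ccccc3)c12
F3 | step 9 | 5,7-bis(benzyloxy)-2-[4-(benzyloxy)phenyl]chroman-4-one (racemic) | O=C1CC(c2ccc(OCc3ccccc3)cc2)Oc2cc(OCc3ccccc3)cc(OCc3ccccc3)c21
F4 | step 9 | 5,7-bis(benzyloxy)-2-[4-(benzyloxy)phenyl]-4H-chromen-4-one | O=c1cc(-c2ccc(OCc3ccccc3)cc2)oc2cc(OCc3ccccc3)cc(OCc3ccccc3)c12
F5 | step 9 | 5,7-bis(benzyloxy)-2-[4-(benzyloxy)phenyl]-3-hydroxy-4H-chromen-4-one | O=c1c(O)c(-c2ccc(OCc3ccccc3)cc2)oc2cc(OCc3ccccc3)cc(OCc3ccccc3)c12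
F6 | step 9 | triethylammonium 5,7-bis(benzyloxy)-2-[4-(benzyloxy)phenyl]-4-oxo-4H-chromen-3-yl sulfate | O=c1c(OS(=O)(=O)[O-])c(-c2ccc(OCc3ccccc3)cc2)oc2cc(OCc3ccccc3)cc(OCc3ccccc3)c12.CC[NH+](CC)CC
F7 | step 4 | 4-methylbenzenesulfenyl chloride | Cc1ccc(SCl)cc1
F8 | step 7 | 1,1-dichloroethene | C=C(Cl)Cl
F9 | step 7 | 4,4,4-trichlorobutan-2-one | CC(=O)CC(Cl)(Cl)Cl
F10 | step 7 | 4,4-dichlorobut-3-en-2-one | CC(=O)C=C(Cl)Cl
F11 | step 11 | methyl 3-oxobutanoate | COC(=O)CC(C)=O
F12 | step 11 | methyl 3-[(trimethylsilyl)oxy]but-2-enoate (E/Z mixture) | COC(=O)C=C(C)O[Si](C)(C)C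
F13 | step 11 | 1-methoxy-1,3-bis[(trimethylsilyl)oxy]buta-1,3-diene | C=C(O[Si](C)(C)C)C=C(OC)O[Si](C)(C)C
F14 | step 11 | 2-[4-(benzyloxy)phenyl]-5,7-dihydroxy-3-(methoxymethoxy)-4H-chromen-4-one | O=c1c(OCOC)c(-c2ccc(OCc3ccccc3)cc2)oc2cc(O)cc(O)c12
F15 | step 12 | 7-(benzyloxy)-2-[4-(benzyloxy)phenyl]-5-hydroxy-4-oxo-4H-chromen-3-yl 2,2,2-trichloroethyl sulfate | O=c1c(OS(=O)(=O)OCC(Cl)(Cl)Cl)c(-c2ccc(OCc3ccccc3)cc2)oc2cc(OCc3ccccc3)cc(O)c12
F16 | step 12 | ammonium 5,7-dihydroxy-2-(4-hydroxyphenyl)-4-oxo-4H-chromen-3-yl sulfate | O=c1c(OS(=O)(=O)[O-])c(-c2ccc(O)cc2)oc2cc(O)cc(O)c12.[NH4+]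
A1 | alternative 1 | 5,7-bis(benzyloxy)-2-[4-(benzyloxy)phenyl]-4H-chromen-4-one | O=c1cc(-c2ccc(OCc3ccccc3)cc2)oc2cc(OCc3ccccc3)cc(OCc3ccccc3)c12
A2 | alternative 1 | 3,5-bis(benzyloxy)-2-iodophenol | Oc1cc(OCc2ccccc2)cc(OCc2ccccc2)c1I
A3 | alternative 1 | 1-(benzyloxy)-4-ethynylbenzene | C#Cc1ccc(OCc2ccccc2)cc1
A4 | alternative 1 | carbon monoxide | [C-]#[O+]
A5 | alternative 2 | 3-(benzyloxy)-5,7-dihydroxy-2-(4-hydroxyphenyl)-4H-chromen-4-one | O=c1c(OCc2ccccc2)c(-c2ccc(O)cc2)oc2cc(O)cc(O)c12
A6 | alternative 2 | benzene-1,3,5-triol (phloroglucinol) | Oc1cc(O)cc(O)c1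
A7 | alternative 2 | ethyl 2-(benzyloxy)-3-(4-hydroxyphenyl)-3-oxopropanoate (racemic) | CCOC(=O)C(OCc1ccccc1)C(=O)c1ccc(O)cc1
A8 | alternative 3 | 2-[4-(benzyloxy)phenyl]-5,7-difluoro-3-(methoxymethoxy)-4H-chromen-4-one | O=c1c(OCOC)c(-c2ccc(OCc3ccccc3)cc2)oc2cc(F)cc(F)c12
A9 | alternative 3 | 1-[4-(benzyloxy)phenyl]-2-(methoxymethoxy)ethan-1-one | COCOCC(=O)c1ccc(OCc2ccccc2)cc1
A10 | alternative 3 | 2,4,6-trifluorobenzoyl chloride | O=C(Cl)c1c(F)cc(F)cc1F
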